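## Analysis of the target

- The target is a 2H-chromene. Benzene ring A (C4a, C5, C6, C7, C8, C8a) is fused to the 2H-pyran ring B (O1, C2, C3=C4). C6 carries an (E)-4-hydroxycinnamoyl group that ends in the phenol ring C.
- Ring A is pentasubstituted: C4 on C4a, OH on C5, the acyl group on C6, OH on C8 and O1 on C8a, with a single hydrogen at C7. C5–OH and C8–OH are para, so ring A is an acyl hydroquinone.
- The only stereocentre is C2, read from the SMILES as (S). It is a fully substituted tertiary ether carbon bearing O1, C3, a methyl group and the 4-hydroxy-4-methylpentyl chain. Methyl and chain differ only beyond their first carbon, and no second stereocentre exists to relay from.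
- Sensitive groups: the hydroquinone (oxidation in base and air), the 2'-hydroxychalcone (Michael acceptor, flavanone closure) and the tertiary alcohol (elimination).
- The O1–C2 bond is the most delicate point. It is allylic to C3=C4 and conjugated with ring A, so acid-promoted heterolysis or electrocyclic opening of ring B (light, heat) passes through a planar dienone and erases C2.
- The difficulty is therefore to set a methyl/alkyl tertiary ether centre as one enantiomer, and never to break O1–C2 afterwards, on a ring that offers no free choice of position.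
- The feature the route exploits: C2 is both the aryl ether carbon of O1 and the allylic carbon of C3=C4. With C3=C4 raised to C3≡C4 and C4–C4a cut, ring B is a tertiary propargyl aryl ether. O1 sits para to the C6 carbonyl (the most acidic phenol of ring A) and C4a sits between two oxygens (its most nucleophilic carbon).

## Retrosynthetic reasoning

**18 ⇒ 17.** No skeletal bond is cut. The phenols on C8 and on ring C are masked as MOM ethers and the tertiary alcohol as a triethylsilyl ether. The hydroquinone is then never exposed to base, and all three groups leave in one mild operation. The forward step must not ionise O1–C2.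

**17 ⇒ 15 + 16.** The Cα=Cβ bond of the enone is cut. The cut is made here and not at C6–C(=O) because the acetyl group is needed from the start: it makes the oxygen that becomes O1 the most acidic phenol and ties the neighbouring OH into a chelate. The forward reaction is a Claisen–Schmidt condensation, which leaves C2 untouched.

**15 ⇒ 14.** C4–C4a of ring B is cut and C3=C4 is raised to an alkyne. C4a lies between two oxygens and needs no pre-functionalisation. Cutting here rather than at O1–C2 means the ring closure does not touch the stereocentre. The forward reaction must close ring B by direct attack of the arene on the activated alkyne; a thermal sigmatropic cascade would break O1–C2 and lose the configuration.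

**14 ⇒ 6 + 13 (key disconnection).** O1–C2 is cut. This divides the molecule into the complete arene 6 and the complete C10 chain 13. It is also the one bond at C2 whose formation can pass through a planar carbon under catalyst control, so racemic 13 is sufficient. The forward reaction must alkylate only the phenol para to the acetyl group, on oxygen, and must set C2 as (S).

**13 ⇒ 9 + 10 + 11, and 9 ⇒ 7 + 8.** The alkyne–carbinol bond is cut: 10 adds to the methyl ketone 9 and the alkoxide is trapped with 11. Ketone 9 is the silyl ether (from 8) of the hydroxy ketone 7, which already holds the hydrated chain terminus. No stereocontrol is needed here.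

**6 ⇒ 5 ⇒ 3 ⇒ 1.** No skeletal change. Ring A is bought as 1 with its three oxygens and the acetyl group in place. The three phenols are told apart by acidity: 2 goes on the most acidic one, 4 on the next, the chelated one stays free, and hydrogenolysis then frees the oxygen that becomes O1.

## Alternatives that were turned down

**Alternative 1: the textbook disconnection.** C4–C4a and O1–C2 are cut together. Condensation of 6 with (2E)-7-hydroxy-3,7-dimethyloct-2-enal A1 under amine catalysis would give, by Knoevenagel condensation, the ring-opened dienone A2, which closes by oxa-6π electrocyclisation to the chromene A3.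
- This is the shortest way to ring B and uses the innate reactivity of ring A.
- It was turned down because A2 is planar and achiral, and its ring closure is a fast, uncatalysed pericyclic step with no bound chiral species. A3 can only form as the racemate.
- The single enantiomer would then need a preparative separation that discards half of an advanced intermediate, with no lever for improvement.

**Alternative 2: ring B and C2 in one palladium step.** O1–C2 is cut with the ring still to be closed. The aldehyde A4 (C-formylation of 6) would take up an (E)-alkenyl nucleophile, and the benzylic alcohol would be converted to the racemic carbonate A5. Zerovalent palladium with a chiral ligand would ionise A5 to a π-allyl complex, and 6-endo attack of the phenol on the trisubstituted terminus would close ring B and set C2 from the racemate.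
- It was turned down for three reasons:
  - A5 is an ortho-hydroxybenzylic carbonate that can ionise without metal to the same kind of planar dienone as A2, a racemic background path.
  - Ring closure requires the aryl group to turn from syn to anti by π–σ–π isomerisation. That isomerisation also exchanges the palladium face at C2, so the outcome depends on two coupled equilibria rather than on the alkene geometry.
  - The precursor costs a formylation, a stereodefined alkenyl reagent and a selective acylation — more steps than the key step saves.

**Alternative 3: chiral pool.** O1–C8a and C3=C4 are cut. The alkoxide of (S)-linalool A6 would displace fluoride from the fluoroarene A7 (SNAr para to the acetyl group) to give the ether A8. Ring-closing metathesis of its two vinyl groups would close ring B, and Markovnikov hydration of the chain alkene would follow.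
- C2 would be bought and never broken, but the route was turned down for four reasons:
  - A7 is a pentasubstituted arene with no short synthesis.
  - A hindered tertiary alkoxide must attack a ring that carries a phenoxide and an enolisable ketone.
  - The linalyl unit of A8 can close onto its own trisubstituted alkene in the metathesis step.
  - The late hydration would have to distinguish the chain alkene from the styrene-like C3=C4.

Key step: step 6

Assumptions:
- Compounds 1, 7 and 16 are taken as purchasable.
- The (S,S) ligand of step 6 is taken to give (S)-14; if the sense of induction is the reverse, its enantiomer is used and nothing else changes.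

## Route

Step 1
Reactants: 1 1-(2,4,5-trihydroxyphenyl)ethan-1-one; 2 benzyl bromide
Product: 3 1-[4-(benzyloxy)-2,5-dihydroxyphenyl]ethan-1-one
Conditions: BnBr (1.05 equiv), NaHCO3 (1.5 equiv), NaI (10 mol %), DMF, 40 °C, argon
Reagents that add atoms: benzyl bromide 2, BrCc1ccccc1
Why: Williamson etherification under acidity control: hydrogen carbonate can deprotonate only the 4-OH, which is para to the acetyl group, while the 2-OH is held in a hydrogen bond to the ketone and the 5-OH is an ordinary phenol, so benzylation should stop at O-4.

Step 2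
Reactants: 3 1-[4-(benzyloxy)-2,5-dihydroxyphenyl]ethan-1-one; 4 chloromethyl methyl ether
Product: 5 1-[4-(benzyloxy)-2-hydroxy-5-(methoxymethoxy)phenyl]ethan-1-one
Conditions: MOMCl (1.2 equiv), i-Pr2NEt (1.5 equiv), CH2Cl2, 0 °C to rt
Reagents that add atoms: chloromethyl methyl ether 4, COCCl
Why: MOM ether formation with an amine base: the free 5-OH reacts and the chelated 2-OH does not; the MOM group is chosen because it survives hydrogenolysis, copper, gold and hydroxide and leaves in the last step.

Step 3
Reactants: 5 1-[4-(benzyloxy)-2-hydroxy-5-(methoxymethoxy)phenyl]ethan-1-one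
Product: 6 1-[2,4-dihydroxy-5-(methoxymethoxy)phenyl]ethan-1-one
Conditions: H2 (1 atm), 10% Pd/C, EtOAc, rt
Reagents that add atoms: none
Why: Hydrogenolysis of the benzyl ether frees the oxygen that becomes O1; the MOM acetal and the aryl ketone should not be touched at one atmosphere and room temperature if the reaction is stopped at full conversion.

Step 4
Reactants: 7 6-hydroxy-6-methylheptan-2-one; 8 triethylsilyl trifluoromethanesulfonate
Product: 9 6-methyl-6-[(triethylsilyl)oxy]heptan-2-one
Conditions: TESOTf (1.1 equiv), 2,6-lutidine (1.5 equiv), CH2Cl2, −78 °C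
Reagents that add atoms: triethylsilyl trifluoromethanesulfonate 8, CC[Si](CC)(CC)OS(=O)(=O)C(F)(F)F
Why: Silylation of the tertiary alcohol with a silyl triflate; the silyl ether keeps this oxygen from consuming Grignard reagent in step 5 and from adding to the copper allenylidene in step 6, and it leaves with the MOM groups at the end.

Step 5
Reactants: 9 6-methyl-6-[(triethylsilyl)oxy]heptan-2-one; 10 ethynylmagnesium bromide; 11 methyl chloroformate
Product: 13 rac-3,7-dimethyl-7-[(triethylsilyl)oxy]oct-1-yn-3-yl methyl carbonate, via bromomagnesium alkoxide 12 (not isolated)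
Conditions: HC≡CMgBr (1.3 equiv), THF, 0 °C to rt; then ClCO2Me (1.5 equiv), 0 °C to rt
Reagents that add atoms: ethynylmagnesium bromide 10, C#C[Mg]Br; methyl chloroformate 11, COC(=O)Cl
Why: 1,2-Addition of the alkynyl Grignard reagent to the methyl ketone and acylation of the tertiary alkoxide in the same flask give the propargylic carbonate; the new stereocentre is formed without control because step 6 is enantioconvergent and uses the racemate.

Step 6
Reactants: 6 1-[2,4-dihydroxy-5-(methoxymethoxy)phenyl]ethan-1-one; 13 rac-3,7-dimethyl-7-[(triethylsilyl)oxy]oct-1-yn-3-yl methyl carbonate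
Product: 14 1-[4-{[(3S)-3,7-dimethyl-7-[(triethylsilyl)oxy]oct-1-yn-3-yl]oxy}-2-hydroxy-5-(methoxymethoxy)phenyl]ethan-1-one
Conditions: 13 (1.2 equiv), Cu(MeCN)4PF6 (5 mol %), 4-(3,5-di-tert-butylphenyl)-2,6-bis[(4S)-4-phenyl-4,5-dihydro-1,3-oxazol-2-yl]pyridine (6 mol %), i-Pr2NEt (1.5 equiv), THF, −20 °C, argon
Reagents that add atoms: carbonate 13, C#CC(C)(CCCC(C)(C)O[Si](CC)(CC)CC)OC(=O)OC
Why: Proposed new method: copper-catalysed enantioconvergent propargylic etherification of a dialkyl tertiary propargylic carbonate with a phenol; the closest known reaction types are the asymmetric propargylic etherification of secondary propargylic esters with phenols and the asymmetric amination of ketone-derived tertiary propargylic carbonates, both with monovalent copper and PYBOX ligands. Mechanism: amine and copper convert the terminal alkyne of 13 into a copper acetylide, and loss of methyl carbonate (then CO2 and methoxide) gives a copper allenylidene whose former carbinol carbon is planar, so both enantiomers of 13 merge into one intermediate. The 4-phenoxide of 6 adds to the γ-carbon on the face left open by the ligand, and protonation of the new copper acetylide releases 14 and the catalyst. The step closes no ring; it forms the O1–C2 bond, joins the whole C10 chain to ring A and sets the only stereocentre. C2 is set by the catalyst alone: the aryl group on the pyridine and the phenyl groups of the oxazolines form a narrow pocket that has to tell the methyl group from the CH2 chain on the allenylidene terminus, which is the uncertain point of the route. Selectivity between the phenols follows from acidity (the OH para to the acetyl group is deprotonated, the chelated one is not), O- over C-alkylation from the acyl-deactivated ring, and γ- over α-attack from the usual polarisation of copper allenylidenes. The silyl ether on the chain removes the only internal nucleophile that could trap the allenylidene in a six-membered ring. The low temperature keeps the thermal rearrangement of 14 and re-ionisation of the product ether slow.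

Step 7
Reactants: 14 1-[4-{[(3S)-3,7-dimethyl-7-[(triethylsilyl)oxy]oct-1-yn-3-yl]oxy}-2-hydroxy-5-(methoxymethoxy)phenyl]ethan-1-one
Product: 15 1-[(2S)-5-hydroxy-8-(methoxymethoxy)-2-methyl-2-{4-methyl-4-[(triethylsilyl)oxy]pentyl}-2H-chromen-6-yl]ethan-1-one
Conditions: [(t-Bu)2(2-biphenylyl)P]Au(NCMe)SbF6 (2 mol %), CH2Cl2, rt, dark
Reagents that add atoms: none
Why: Gold-catalysed intramolecular hydroarylation (6-endo-dig Friedel–Crafts alkenylation): the cationic monovalent gold–alkyne complex is attacked by the only free carbon ortho to the ether oxygen, which lies between two oxygens, and protodeauration gives C3=C4 and ring B. The O1–C2 bond is never broken, so the configuration of 14 is carried into 15, whereas the thermal Claisen cascade of aryl propargyl ethers would pass through a planar ring-opened dienone and is avoided by working at room temperature.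

Step 8
Reactants: 15 1-[(2S)-5-hydroxy-8-(methoxymethoxy)-2-methyl-2-{4-methyl-4-[(triethylsilyl)oxy]pentyl}-2H-chromen-6-yl]ethan-1-one; 16 4-(methoxymethoxy)benzaldehyde
Product: 17 (2E)-1-[(2S)-5-hydroxy-8-(methoxymethoxy)-2-methyl-2-{4-methyl-4-[(triethylsilyl)oxy]pentyl}-2H-chromen-6-yl]-3-[4-(methoxymethoxy)phenyl]prop-2-en-1-one
Conditions: KOH (50% aq., 10 equiv), EtOH, 0 °C to rt, argon, dark
Reagents that add atoms: 4-(methoxymethoxy)benzaldehyde 16, COCOc1ccc(C=O)cc1
Why: Claisen–Schmidt condensation: the enolate of the methyl ketone adds to the non-enolisable aldehyde and the aldol eliminates to the (E)-enone, the thermodynamic isomer; the chelated 5-OH may stay free, the MOM group on O-8 keeps the hydroquinone from oxidation in base, and C2 has no acidic hydrogen and is not affected.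

Step 9
Reactants: 17 (2E)-1-[(2S)-5-hydroxy-8-(methoxymethoxy)-2-methyl-2-{4-methyl-4-[(triethylsilyl)oxy]pentyl}-2H-chromen-6-yl]-3-[4-(methoxymethoxy)phenyl]prop-2-en-1-one
Product: 18 (2E)-1-[(2S)-5,8-dihydroxy-2-(4-hydroxy-4-methylpentyl)-2-methyl-2H-chromen-6-yl]-3-(4-hydroxyphenyl)prop-2-en-1-one
Conditions: HCl (3 M aq.)/MeOH/THF (1:8:2), rt, argon, dark
Reagents that add atoms: none
Why: Acid-catalysed acetal exchange removes both phenolic MOM groups and solvolysis removes the tertiary silyl ether in one operation; dilute acid at room temperature is used so that protonation of O1 and ionisation of O1–C2, the only path that could erode C2, stays slow, and argon and darkness protect the acyl hydroquinone and the photolabile chromene.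

## Compound list

1 | 1-(2,4,5-trihydroxyphenyl)ethan-1-one | CC(=O)c1cc(O)c(O)cc1O | starting material
2 | benzyl bromide | BrCc1ccccc1 | starting material
3 | 1-[4-(benzyloxy)-2,5-dihydroxyphenyl]ethan-1-one | CC(=O)c1cc(O)c(OCc2ccccc2)cc1O | intermediate
4 | chloromethyl methyl ether | COCCl | starting material
5 | 1-[4-(benzyloxy)-2-hydroxy-5-(methoxymethoxy)phenyl]ethan-1-one | CC(=O)c1cc(OCOC)c(OCc2ccccc2)cc1O | intermediate
6 | 1-[2,4-dihydroxy-5-(methoxymethoxy)phenyl]ethan-1-one | CC(=O)c1cc(OCOC)c(O)cc1O | intermediate
7 | 6-hydroxy-6-methylheptan-2-one | CC(=O)CCCC(C)(C)O | starting material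
8 | triethylsilyl trifluoromethanesulfonate | CC[Si](CC)(CC)OS(=O)(=O)C(F)(F)F | starting material
9 | 6-methyl-6-[(triethylsilyl)oxy]heptan-2-one | CC(=O)CCCC(C)(C)O[Si](CC)(CC)CC | intermediate
10 | ethynylmagnesium bromide | C#C[Mg]Br | starting material
11 | methyl chloroformate | COC(=O)Cl | starting material
12 | bromomagnesium rac-3,7-dimethyl-7-[(triethylsilyl)oxy]oct-1-yn-3-olate | C#CC(C)(CCCC(C)(C)O[Si](CC)(CC)CC)O[Mg]Br | intermediate
13 | rac-3,7-dimethyl-7-[(triethylsilyl)oxy]oct-1-yn-3-yl methyl carbonate | C#CC(C)(CCCC(C)(C)O[Si](CC)(CC)CC)OC(=O)OC | intermediate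
14 | 1-[4-{[(3S)-3,7-dimethyl-7-[(triethylsilyl)oxy]oct-1-yn-3-yl]oxy}-2-hydroxy-5-(methoxymethoxy)phenyl]ethan-1-one | C#C[C@](C)(CCCC(C)(C)O[Si](CC)(CC)CC)Oc1cc(O)c(C(C)=O)cc1OCOC | intermediate
15 | 1-[(2S)-5-hydroxy-8-(methoxymethoxy)-2-methyl-2-{4-methyl-4-[(triethylsilyl)oxy]pentyl}-2H-chromen-6-yl]ethan-1-one | CC[Si](CC)(CC)OC(C)(C)CCC[C@@]1(C)C=Cc2c(O)c(C(C)=O)cc(OCOC)c2O1 | intermediate
16 | 4-(methoxymethoxy)benzaldehyde | COCOc1ccc(C=O)cc1 | starting material
17 | (2E)-1-[(2S)-5-hydroxy-8-(methoxymethoxy)-2-methyl-2-{4-methyl-4-[(triethylsilyl)oxy]pentyl}-2H-chromen-6-yl]-3-[4-(methoxymethoxy)phenyl]prop-2-en-1-one | CC[Si](CC)(CC)OC(C)(C)CCC[C@@]1(C)C=Cc2c(O)c(C(=O)/C=C/c3ccc(OCOC)cc3)cc(OCOC)c2O1 | intermediate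
18 | (2E)-1-[(2S)-5,8-dihydroxy-2-(4-hydroxy-4-methylpentyl)-2-methyl-2H-chromen-6-yl]-3-(4-hydroxyphenyl)prop-2-en-1-one | CC(C)(O)CCC[C@@]1(C)C=Cc2c(O)c(C(=O)/C=C/c3ccc(O)cc3)cc(O)c2O1 | target

## Step count and least certain steps

Total step count: 9. Longest linear sequence: 7 (steps 1, 2, 3, 6, 7, 8, 9).

**Step 6 (key step, proposed new method).**
- What may go wrong: poor facial discrimination at the planar allenylidene carbon, because the pocket has to distinguish a methyl group from an unbranched CH2 chain. Also possible are competing attack through the ring carbon between the two oxygens, and slow re-ionisation of the product ether.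
- Fallback (known chemistry): it sets out from 9 and 6 and returns at 14.
  - Horner–Wadsworth–Emmons olefination of 9 with triethyl phosphonoacetate (NaH, THF) gives ethyl (2E)-3,7-dimethyl-7-[(triethylsilyl)oxy]oct-2-enoate F1, freed from the minor Z isomer by chromatography.
  - DIBAL-H reduction gives (2E)-3,7-dimethyl-7-[(triethylsilyl)oxy]oct-2-en-1-ol F2.
  - Methyl chloroformate and pyridine give (2E)-3,7-dimethyl-7-[(triethylsilyl)oxy]oct-2-en-1-yl methyl carbonate F3.
  - Tsuji–Trost asymmetric allylic etherification of 6 with F3 (Pd2(dba)3·CHCl3, N,N'-(cyclohexane-1,2-diyl)bis[2-(diphenylphosphanyl)benzamide] of the fitting configuration, CH2Cl2, rt) should give the branched tertiary ether 1-[4-{[(3S)-3,7-dimethyl-7-[(triethylsilyl)oxy]oct-1-en-3-yl]oxy}-2-hydroxy-5-(methoxymethoxy)phenyl]ethan-1-one F4. Here the methyl/chain difference is encoded in the E geometry of the alkene, so the ligand only has to choose a face of the π-allyl complex.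
  - Lemieux–Johnson cleavage of the vinyl group (OsO4 cat., NaIO4, 2,6-lutidine, dioxane/water) gives the aldehyde (2S)-2-[4-acetyl-5-hydroxy-2-(methoxymethoxy)phenoxy]-2,6-dimethyl-6-[(triethylsilyl)oxy]heptanal F5, which cannot epimerise.
  - Seyferth–Gilbert homologation with the Ohira–Bestmann reagent (K2CO3, MeOH, rt) returns 14.

**Step 7.**
- What may go wrong: gold-promoted ionisation of the tertiary propargylic C–O bond, competing with cyclisation because the ring is deactivated by the acetyl group. This would cause loss of the chain or erosion of the configuration. Catalyst inhibition by the chelating hydroxy ketone is also possible.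
- Fallback: it sets out from 14 and returns at 15.
  - Hydroboration of the alkyne with dicyclohexylborane (excess, THF, 0 °C) and oxidation with NaBO3·4H2O give (3S)-3-[4-acetyl-5-hydroxy-2-(methoxymethoxy)phenoxy]-3,7-dimethyl-7-[(triethylsilyl)oxy]octanal F6.
  - Ortho-hydroxyalkylation directed by the magnesium phenoxide (EtMgBr, 1 equiv, toluene, rt) closes ring B at C4–C4a to 1-[(2S)-4,5-dihydroxy-8-(methoxymethoxy)-2-methyl-2-{4-methyl-4-[(triethylsilyl)oxy]pentyl}-3,4-dihydro-2H-chromen-6-yl]ethan-1-one F7.
  - Dehydration of the benzylic alcohol (PPTS, toluene, 50 °C) gives 15. O1–C2 stays intact throughout.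

**Step 9.**
- What may go wrong: acid-promoted heterolysis of O1–C2 followed by re-closure, which would erode the enantiomeric purity. Acid-promoted addition of methanol across C3=C4 and closure of the 2'-hydroxychalcone to a flavanone are further risks.
- Fallback: it sets out from 17 and returns at 18.
  - TMSOTf and 2,2'-bipyridyl (CH2Cl2, 0 °C) convert the aryl MOM ethers into silyl ethers without free Brønsted acid. Aqueous work-up gives (2E)-1-[(2S)-5,8-dihydroxy-2-methyl-2-{4-methyl-4-[(triethylsilyl)oxy]pentyl}-2H-chromen-6-yl]-3-(4-hydroxyphenyl)prop-2-en-1-one F8.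
  - Buffered fluoride (TBAF, AcOH, THF, 0 °C) removes the silyl ether to give 18.

**Step 1.**
- What may go wrong: incomplete site selectivity (alkylation of the 5-oxygen or double alkylation) and air oxidation of the electron-rich triol in base.
- Fallback: it sets out from the purchasable 1-[4-(benzyloxy)-2-hydroxyphenyl]ethan-1-one F9 and returns at 3.
  - Elbs persulfate oxidation (K2S2O8, aq. NaOH, 0 °C to rt) introduces oxygen para to the phenoxide as potassium 5-acetyl-2-(benzyloxy)-4-hydroxyphenyl sulfate F10.
  - Hydrolysis of the sulfate (dilute HCl, 60 °C) gives 3.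

## Further compounds

F1 | step 6 | ethyl (2E)-3,7-dimethyl-7-[(triethylsilyl)oxy]oct-2-enoate | CCOC(=O)/C=C(\C)CCCC(C)(C)O[Si](CC)(CC)CC
F2 | step 6 | (2E)-3,7-dimethyl-7-[(triethylsilyl)oxy]oct-2-en-1-ol | OC/C=C(\C)CCCC(C)(C)O[Si](CC)(CC)CC
F3 | step 6 | (2E)-3,7-dimethyl-7-[(triethylsilyl)oxy]oct-2-en-1-yl methyl carbonate | COC(=O)OC/C=C(\C)CCCC(C)(C)O[Si](CC)(CC)CC
F4 | step 6 | 1-[4-{[(3S)-3,7-dimethyl-7-[(triethylsilyl)oxy]oct-1-en-3-yl]oxy}-2-hydroxy-5-(methoxymethoxy)phenyl]ethan-1-one | C=C[C@](C)(CCCC(C)(C)O[Si](CC)(CC)CC)Oc1cc(O)c(C(C)=O)cc1OCOC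
F5 | step 6 | (2S)-2-[4-acetyl-5-hydroxy-2-(methoxymethoxy)phenoxy]-2,6-dimethyl-6-[(triethylsilyl)oxy]heptanal | O=C[C@](C)(CCCC(C)(C)O[Si](CC)(CC)CC)Oc1cc(O)c(C(C)=O)cc1OCOC
F6 | step 7 | (3S)-3-[4-acetyl-5-hydroxy-2-(methoxymethoxy)phenoxy]-3,7-dimethyl-7-[(triethylsilyl)oxy]octanal | O=CC[C@](C)(CCCC(C)(C)O[Si](CC)(CC)CC)Oc1cc(O)c(C(C)=O)cc1OCOC
F7 | step 7 | 1-[(2S)-4,5-dihydroxy-8-(methoxymethoxy)-2-methyl-2-{4-methyl-4-[(triethylsilyl)oxy]pentyl}-3,4-dihydro-2H-chromen-6-yl]ethan-1-one (both C4 epimers) | CC[Si](CC)(CC)OC(C)(C)CCC[C@@]1(C)CC(O)c2c(O)c(C(C)=O)cc(OCOC)c2O1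
F8 | step 9 | (2E)-1-[(2S)-5,8-dihydroxy-2-methyl-2-{4-methyl-4-[(triethylsilyl)oxy]pentyl}-2H-chromen-6-yl]-3-(4-hydroxyphenyl)prop-2-en-1-one | CC[Si](CC)(CC)OC(C)(C)CCC[C@@]1(C)C=Cc2c(O)c(C(=O)/C=C/c3ccc(O)cc3)cc(O)c2O1
F9 | step 1 | 1-[4-(benzyloxy)-2-hydroxyphenyl]ethan-1-one | CC(=O)c1ccc(OCc2ccccc2)cc1O
F10 | step 1 | potassium 5-acetyl-2-(benzyloxy)-4-hydroxyphenyl sulfate | CC(=O)c1cc(OS(=O)(=O)[O-])c(OCc2ccccc2)cc1O.[K+]
A1 | alternative 1 | (2E)-7-hydroxy-3,7-dimethyloct-2-enal | CC(C)(O)CCC/C(C)=C/C=O
A2 | alternative 1 | 4-acetyl-3-hydroxy-2-(7-hydroxy-3,7-dimethyloct-2-en-1-ylidene)-6-(methoxymethoxy)cyclohexa-3,5-dien-1-one | CC(=O)C1=C(O)C(=CC=C(C)CCCC(C)(C)O)C(=O)C(OCOC)=C1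
A3 | alternative 1 | rac-1-[5-hydroxy-2-(4-hydroxy-4-methylpentyl)-8-(methoxymethoxy)-2-methyl-2H-chromen-6-yl]ethan-1-one | CC(C)(O)CCCC1(C)C=Cc2c(O)c(C(C)=O)cc(OCOC)c2O1
A4 | alternative 2 | 3-acetyl-2,6-dihydroxy-5-(methoxymethoxy)benzaldehyde | CC(=O)c1cc(OCOC)c(O)c(C=O)c1O
A5 | alternative 2 | rac-(2E)-1-[3-acetyl-2,6-dihydroxy-5-(methoxymethoxy)phenyl]-3,7-dimethyl-7-[(triethylsilyl)oxy]oct-2-en-1-yl methyl carbonate | CC(=O)c1cc(OCOC)c(O)c(C(OC(=O)OC)/C=C(\C)CCCC(C)(C)O[Si](CC)(CC)CC)c1O
A6 | alternative 3 | (3S)-3,7-dimethylocta-1,6-dien-3-ol | C=C[C@@](C)(O)CCC=C(C)C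
A7 | alternative 3 | 1-[3-ethenyl-4-fluoro-2-hydroxy-5-(methoxymethoxy)phenyl]ethan-1-one | CC(=O)c1cc(OCOC)c(F)c(C=C)c1O
A8 | alternative 3 | 1-[4-{[(3S)-3,7-dimethylocta-1,6-dien-3-yl]oxy}-3-ethenyl-2-hydroxy-5-(methoxymethoxy)phenyl]ethan-1-one | CC(=O)c1cc(OCOC)c(O[C@](C)(C=C)CCC=C(C)C)c(C=C)c1O
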